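**Plan**
Retrosynthetic cuts, in order: the 5-O-methyl and three O-benzyl groups; O1''–C2'' and C2''–C3'' of the unit 2 pyranone; C2=C3 and then O1–C2 of ring C in unit 1; the C6–O–ring D ether; C4a–C4.
Enabling feature: in ring C of unit 1, C2=C3 lies between the C4 ketone and C2, a carboxyl-level carbon bound to O1 and ring B. C3 can therefore be a keto-stabilised ylide carbon and C2 the carbonyl carbon of an aroyl ester on O1, and ring A holds both (through C4a and C8a) within reach of a six-membered closure.
Forward: the fully oxygenated ring A is acetylated, tied to ring D through oxygen, esterified with the ring B acid and converted into the phosphorane, and ring C then closes. The ring D ester next carries the Baker–Venkataraman build-up of rings C'' and A''.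
The 5-OH/7-OMe pattern comes from chelation-directed BCl3 cleavage of the peri methoxy group alone.
Stereochemistry: the target has no stereocentre and no configurable double bond, so nothing has to be set.

Key step: step 6

Remark: unprimed locants and rings A, B, C belong to the 7-methoxyflavone (unit 1). Doubly primed locants and rings A'', C'' belong to the apigenin half (unit 2), whose 2-aryl ring is ring D. The four building blocks are assumed purchasable, and 1,3-diketones are drawn in the keto form.

**Step 1**
Reactants: 1 2,6-dimethoxyhydroquinone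
Product: 2 1-(3,6-dihydroxy-2,4-dimethoxyphenyl)ethanone
Conditions: AcOH, BF3·OEt2, 90 °C, Ar; then H2O
Reagents that add atoms: acetic acid, CC(=O)O
Why: Friedel–Crafts (Nencki-type) C-acylation, in which the two free ring positions are equivalent, each is ortho to the unhindered hydroxyl and para to a methoxy group, and the boron chelate of the ortho-hydroxyketone deactivates the ring towards a second acylation.

**Step 2**
Reactants: 2 1-(3,6-dihydroxy-2,4-dimethoxyphenyl)ethanone; 3 methyl 4-fluorobenzoate
Product: 4 methyl 4-(3-acetyl-4-hydroxy-2,6-dimethoxyphenoxy)benzoate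
Conditions: K2CO3 (2.5 equiv), 3 (1.5 equiv), dry degassed DMSO, 110 °C, Ar
Reagents that add atoms: none
Why: Nucleophilic aromatic substitution (addition–elimination) on the para-ester-activated fluoride, in which the phenoxide between the two methoxy groups is electron-rich and unconjugated while the other is tied to the acetyl group as a vinylogous carboxylate, matching the known selective alkylation of the unchelated hydroxyl of this acetophenone.

**Step 3**
Reactants: 4 methyl 4-(3-acetyl-4-hydroxy-2,6-dimethoxyphenoxy)benzoate; 5 4-benzyloxybenzoic acid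
Product: 6 methyl 4-{3-acetyl-4-[4-(benzyloxy)benzoyloxy]-2,6-dimethoxyphenoxy}benzoate
Conditions: DCC, DMAP (0.2 equiv), CH2Cl2, 0 °C → rt
Reagents that add atoms: none
Why: Steglich esterification, in which the acylpyridinium species formed by DMAP is reactive enough to acylate the only remaining, hydrogen-bonded phenol, as is routine for 2-hydroxyacetophenones.

**Step 4**
Reactants: 6 methyl 4-{3-acetyl-4-[4-(benzyloxy)benzoyloxy]-2,6-dimethoxyphenoxy}benzoate
Product: 8 methyl 4-{4-[4-(benzyloxy)benzoyloxy]-3-(bromoacetyl)-2,6-dimethoxyphenoxy}benzoate, via trimethylsilyl enol ether 7 (not isolated)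
Conditions: Me3SiOTf, Et3N, CH2Cl2, 0 °C; crude 7, NBS, THF, −78 → 0 °C
Reagents that add atoms: trimethylsilyl trifluoromethanesulfonate, C[Si](C)(C)OS(=O)(=O)C(F)(F)F (silyl group of 7 only); N-bromosuccinimide, O=C1CCC(=O)N1Br
Why: Soft enolisation followed by bromination of the silyl enol ether, which forms no free enolate (so no premature aroyl shift) and lets the enol ether consume NBS at low temperature well before the one activated ring A C–H can be brominated.

**Step 5**
Reactants: 8 methyl 4-{4-[4-(benzyloxy)benzoyloxy]-3-(bromoacetyl)-2,6-dimethoxyphenoxy}benzoate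
Product: 10 methyl 4-{4-[4-(benzyloxy)benzoyloxy]-2,6-dimethoxy-3-[(triphenyl-λ5-phosphanylidene)acetyl]phenoxy}benzoate, via phosphonium bromide 9 (not isolated)
Conditions: PPh3, CH2Cl2, rt; then 10% aq. Na2CO3, 0 °C, brief biphasic stirring
Reagents that add atoms: triphenylphosphine, c1ccc(cc1)P(c1ccccc1)c1ccccc1
Why: SN2 quaternisation of PPh3 at the primary phenacyl carbon followed by deprotonation of the acidic phenacylphosphonium salt, for which cold carbonate suffices, so that the aryl ester is spared and the stabilised ylide can be kept below the temperature at which it cyclises.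

**Step 6**
Reactants: 10 methyl 4-{4-[4-(benzyloxy)benzoyloxy]-2,6-dimethoxy-3-[(triphenyl-λ5-phosphanylidene)acetyl]phenoxy}benzoate
Product: 11 methyl 4-({2-[4-(benzyloxy)phenyl]-5,7-dimethoxy-4-oxo-4H-chromen-6-yl}oxy)benzoate
Conditions: dry toluene (0.02 M), reflux, Ar
Reagents that add atoms: none
Why: Thermal activation lets ylide carbon C3 add to the carbonyl carbon of the aroyl ester on O1, the 2-oxido-3-phosphonio betaine closes to an oxaphosphetane, and cycloreversion expels Ph3PO and leaves C2=C3, so the pyranone appears directly at its final oxidation level. The closest known reaction type is the intramolecular Wittig olefination of an ester carbonyl by ortho-acyloxyphenacylidene phosphoranes, an established entry to chromones and flavones. Ring C (C3–C4–C4a–C8a–O1–C2) closes in the 6-exo-trig mode, the attacked C=O oxygen lying outside the new ring. No stereocentre is created and the new double bond is endocyclic, so no geometry has to be controlled. The step must distinguish the aryl ester on O1 from the methyl ester on ring D, and this is secured by geometry (only the former can reach C3 through a six-membered array), by the inertness of keto-stabilised ylides towards alkyl benzoates and by dilution. An O-to-C aroyl shift would not be a dead end, because the resulting phenol re-closes onto the same betaine, and the neutral medium forms the bond away from the crowded C5/C6 edge and leaves the methoxy, benzyl and ester groups untouched.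

**Step 7**
Reactants: 11 methyl 4-({2-[4-(benzyloxy)phenyl]-5,7-dimethoxy-4-oxo-4H-chromen-6-yl}oxy)benzoate
Product: 12 4-({2-[4-(benzyloxy)phenyl]-5,7-dimethoxy-4-oxo-4H-chromen-6-yl}oxy)benzoic acid
Conditions: LiOH·H2O, THF/MeOH/H2O, rt; then 1 M HCl
Reagents that add atoms: lithium hydroxide, [Li+].[OH-]
Why: Saponification of an unhindered methyl benzoate, which proceeds at room temperature, whereas opening of a 2-arylchromone by hydroxide needs hot concentrated alkali.

**Step 8**
Reactants: 13 2',4',6'-trihydroxyacetophenone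
Product: 14 1-[2,4-bis(benzyloxy)-6-hydroxyphenyl]ethanone
Conditions: BnBr (2.05 equiv), K2CO3, DMF, rt → 60 °C
Reagents that add atoms: benzyl bromide, BrCc1ccccc1
Why: Williamson etherification that stops at the known dibenzyl ether because the last hydroxyl is locked in a hydrogen bond to the acetyl group and its phenoxide is the least nucleophilic.

**Step 9**
Reactants: 12 4-({2-[4-(benzyloxy)phenyl]-5,7-dimethoxy-4-oxo-4H-chromen-6-yl}oxy)benzoic acid; 14 1-[2,4-bis(benzyloxy)-6-hydroxyphenyl]ethanone
Product: 15 2-acetyl-3,5-bis(benzyloxy)phenyl 4-({2-[4-(benzyloxy)phenyl]-5,7-dimethoxy-4-oxo-4H-chromen-6-yl}oxy)benzoate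
Conditions: DCC, DMAP (0.3 equiv), CH2Cl2, rt
Reagents that add atoms: none
Why: Steglich esterification, the usual way to load a benzoic acid onto a 2-hydroxy-4,6-dialkoxyacetophenone ahead of an acyl migration, with nothing else in either partner able to be acylated.

**Step 10**
Reactants: 15 2-acetyl-3,5-bis(benzyloxy)phenyl 4-({2-[4-(benzyloxy)phenyl]-5,7-dimethoxy-4-oxo-4H-chromen-6-yl}oxy)benzoate
Product: 16 1-[2,4-bis(benzyloxy)-6-hydroxyphenyl]-3-[4-({2-[4-(benzyloxy)phenyl]-5,7-dimethoxy-4-oxo-4H-chromen-6-yl}oxy)phenyl]propane-1,3-dione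
Conditions: LiN(SiMe3)2 (3 equiv), THF, −78 → −10 °C; then 1 M HCl
Reagents that add atoms: none
Why: Baker–Venkataraman rearrangement, in which the acetyl enolate attacks the neighbouring aryl ester in an intramolecular Claisen-type O-to-C acyl shift and the non-nucleophilic amide base cannot add to C2 of the finished ring C.

**Step 11**
Reactants: 16 1-[2,4-bis(benzyloxy)-6-hydroxyphenyl]-3-[4-({2-[4-(benzyloxy)phenyl]-5,7-dimethoxy-4-oxo-4H-chromen-6-yl}oxy)phenyl]propane-1,3-dione
Product: 17 6-{4-[5,7-bis(benzyloxy)-4-oxo-4H-chromen-2-yl]phenoxy}-2-[4-(benzyloxy)phenyl]-5,7-dimethoxy-4H-chromen-4-one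
Conditions: NaOAc, AcOH, 110 °C
Reagents that add atoms: none
Why: Cyclodehydration of an ortho-hydroxyaryl 1,3-diketone (hemiketal formation at the ring D carbonyl, then loss of water) closes ring C'', and the buffered acid is the variant used when benzyl ethers have to be kept.

**Step 12**
Reactants: 17 6-{4-[5,7-bis(benzyloxy)-4-oxo-4H-chromen-2-yl]phenoxy}-2-[4-(benzyloxy)phenyl]-5,7-dimethoxy-4H-chromen-4-one
Product: 18 isocryptomerin, 6-[4-(5,7-dihydroxy-4-oxo-4H-chromen-2-yl)phenoxy]-5-hydroxy-2-(4-hydroxyphenyl)-7-methoxy-4H-chromen-4-one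
Conditions: BCl3 (1 M in CH2Cl2, 12 equiv), C6HMe5 (10 equiv), CH2Cl2, −78 °C → rt; then 1 M HCl, THF
Reagents that add atoms: none
Why: Lewis-acid ether cleavage, in which BCl3 bridges the C4 carbonyl and the peri 5-methoxy oxygen so that chloride removes only that methyl group, the benzyl ethers ionise with their cations trapped by pentamethylbenzene, the unchelated 7-methoxy group and the diaryl ether persist, and the aprotic medium rules out a Wessely–Moser ring-opening isomerisation.

**Compound list**
1 | 2,6-dimethoxyhydroquinone | COc1cc(O)cc(OC)c1O | starting material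
2 | 1-(3,6-dihydroxy-2,4-dimethoxyphenyl)ethanone | CC(=O)c1c(O)cc(OC)c(O)c1OC | intermediate
3 | methyl 4-fluorobenzoate | COC(=O)c1ccc(F)cc1 | starting material
4 | methyl 4-(3-acetyl-4-hydroxy-2,6-dimethoxyphenoxy)benzoate | COC(=O)c1ccc(Oc2c(OC)cc(O)c(C(C)=O)c2OC)cc1 | intermediate
5 | 4-benzyloxybenzoic acid | OC(=O)c1ccc(OCc2ccccc2)cc1 | starting material
6 | methyl 4-{3-acetyl-4-[4-(benzyloxy)benzoyloxy]-2,6-dimethoxyphenoxy}benzoate | COC(=O)c1ccc(Oc2c(OC)cc(OC(=O)c3ccc(OCc4ccccc4)cc3)c(C(C)=O)c2OC)cc1 | intermediate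
7 | trimethylsilyl enol ether of 6 (not isolated) | COC(=O)c1ccc(Oc2c(OC)cc(OC(=O)c3ccc(OCc4ccccc4)cc3)c(C(=C)O[Si](C)(C)C)c2OC)cc1 | intermediate
8 | methyl 4-{4-[4-(benzyloxy)benzoyloxy]-3-(bromoacetyl)-2,6-dimethoxyphenoxy}benzoate | COC(=O)c1ccc(Oc2c(OC)cc(OC(=O)c3ccc(OCc4ccccc4)cc3)c(C(=O)CBr)c2OC)cc1 | intermediate
9 | phenacyltriphenylphosphonium bromide derived from 8 (not isolated) | COC(=O)c1ccc(Oc2c(OC)cc(OC(=O)c3ccc(OCc4ccccc4)cc3)c(C(=O)C[P+](c3ccccc3)(c3ccccc3)c3ccccc3)c2OC)cc1.[Br-] | intermediate
10 | methyl 4-{4-[4-(benzyloxy)benzoyloxy]-2,6-dimethoxy-3-[(triphenyl-λ5-phosphanylidene)acetyl]phenoxy}benzoate | COC(=O)c1ccc(Oc2c(OC)cc(OC(=O)c3ccc(OCc4ccccc4)cc3)c(C(=O)C=P(c3ccccc3)(c3ccccc3)c3ccccc3)c2OC)cc1 | intermediate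
11 | methyl 4-({2-[4-(benzyloxy)phenyl]-5,7-dimethoxy-4-oxo-4H-chromen-6-yl}oxy)benzoate | COC(=O)c1ccc(Oc2c(OC)cc3oc(-c4ccc(OCc5ccccc5)cc4)cc(=O)c3c2OC)cc1 | intermediate
12 | 4-({2-[4-(benzyloxy)phenyl]-5,7-dimethoxy-4-oxo-4H-chromen-6-yl}oxy)benzoic acid | OC(=O)c1ccc(Oc2c(OC)cc3oc(-c4ccc(OCc5ccccc5)cc4)cc(=O)c3c2OC)cc1 | intermediate
13 | 2',4',6'-trihydroxyacetophenone | CC(=O)c1c(O)cc(O)cc1O | starting material
14 | 1-[2,4-bis(benzyloxy)-6-hydroxyphenyl]ethanone | CC(=O)c1c(O)cc(OCc2ccccc2)cc1OCc1ccccc1 | intermediate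
15 | 2-acetyl-3,5-bis(benzyloxy)phenyl 4-({2-[4-(benzyloxy)phenyl]-5,7-dimethoxy-4-oxo-4H-chromen-6-yl}oxy)benzoate | CC(=O)c1c(OC(=O)c2ccc(Oc3c(OC)cc4oc(-c5ccc(OCc6ccccc6)cc5)cc(=O)c4c3OC)cc2)cc(OCc2ccccc2)cc1OCc1ccccc1 | intermediate
16 | 1-[2,4-bis(benzyloxy)-6-hydroxyphenyl]-3-[4-({2-[4-(benzyloxy)phenyl]-5,7-dimethoxy-4-oxo-4H-chromen-6-yl}oxy)phenyl]propane-1,3-dione | O=C(CC(=O)c1c(O)cc(OCc2ccccc2)cc1OCc1ccccc1)c1ccc(Oc2c(OC)cc3oc(-c4ccc(OCc5ccccc5)cc4)cc(=O)c3c2OC)cc1 | intermediate
17 | 6-{4-[5,7-bis(benzyloxy)-4-oxo-4H-chromen-2-yl]phenoxy}-2-[4-(benzyloxy)phenyl]-5,7-dimethoxy-4H-chromen-4-one | COc1cc2oc(-c3ccc(OCc4ccccc4)cc3)cc(=O)c2c(OC)c1Oc1ccc(-c2cc(=O)c3c(OCc4ccccc4)cc(OCc4ccccc4)cc3o2)cc1 | intermediate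
18 | isocryptomerin | COc1cc2oc(-c3ccc(O)cc3)cc(=O)c2c(O)c1Oc1ccc(-c2cc(=O)c3c(O)cc(O)cc3o2)cc1 | target

**Step count**
Total steps: 12. Longest linear sequence: 11 steps (1–7 and 9–12, from 1). Step 8 is the side branch.

**Steps most likely to fail**

1. Step 2. An ester is only a moderate activator. At the temperature required, the displacement may be overtaken by oxidation of the hydroquinone dianion, by arylation through the chelated oxygen or by methyl transfer from the ester to the phenoxide.
The fallback sets out from 2 and returns at 4, delivering the aryl group by ligand coupling at trivalent iodine instead of addition–elimination. Methyl 4-iodobenzoate is oxidised with mCPBA and TsOH·H2O in MeCN and captured with 1,3,5-trimethoxybenzene to give (4-methoxycarbonylphenyl)(2,4,6-trimethoxyphenyl)iodonium tosylate F1. Treating 2 with this salt and K2CO3 in MeCN at about 40 °C should pass the electron-poor aryl group to the unchelated phenoxide and give 4. This reaction type tolerates two ortho substituents.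

2. Step 6. Closure on the crowded ring may be sluggish. Hydrolysis of the ylide by adventitious water could then compete, or the aroyl group could come to rest on C3 after an O-to-C shift without loss of the phosphine oxide.
The fallback sets out from 6 and returns at 11, skipping steps 4 and 5. LiN(SiMe3)2 in THF (−78 → 0 °C) brings about a Baker–Venkataraman shift to methyl 4-(3-{3-[4-(benzyloxy)phenyl]-3-oxopropanoyl}-4-hydroxy-2,6-dimethoxyphenoxy)benzoate F2. NaOAc/AcOH at 110 °C, or a trace of H2SO4 in AcOH, then closes O1–C2 with loss of water to give 11.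

3. Step 12. Four ether cleavages are asked of one pot. Partly deprotected boron chelates may precipitate from CH2Cl2 and stall the 5-O-demethylation. Benzyl cations may also be captured by the electron-rich ring A'', and long warming may begin to erode the 7-methyl ether.
The fallback sets out from 17 and returns at 18, separating the two tasks by mechanism. Hydrogenolysis (H2, Pd/C, THF/MeOH, rt) removes the three benzyl groups to give 6-[4-(5,7-dihydroxy-4-oxo-4H-chromen-2-yl)phenoxy]-2-(4-hydroxyphenyl)-5,7-dimethoxy-4H-chromen-4-one F3. AlCl3 in MeCN at reflux, a medium in which the polyphenol dissolves as its aluminium complex, followed by dilute HCl, then cleaves only the chelated 5-methoxy group to give 18.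

**Further compounds**
F1 | step 2 | (4-methoxycarbonylphenyl)(2,4,6-trimethoxyphenyl)iodonium tosylate | COC(=O)c1ccc([I+]c2c(OC)cc(OC)cc2OC)cc1.Cc1ccc(cc1)S(=O)(=O)[O-]
F2 | step 6 | methyl 4-(3-{3-[4-(benzyloxy)phenyl]-3-oxopropanoyl}-4-hydroxy-2,6-dimethoxyphenoxy)benzoate | COC(=O)c1ccc(Oc2c(OC)cc(O)c(C(=O)CC(=O)c3ccc(OCc4ccccc4)cc3)c2OC)cc1
F3 | step 12 | 6-[4-(5,7-dihydroxy-4-oxo-4H-chromen-2-yl)phenoxy]-2-(4-hydroxyphenyl)-5,7-dimethoxy-4H-chromen-4-one | COc1cc2oc(-c3ccc(O)cc3)cc(=O)c2c(OC)c1Oc1ccc(-c2cc(=O)c3c(O)cc(O)cc3o2)cc1
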